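**Retrosynthetic overview**

1. The strategy rests on the benzene ring itself. C1 (CO2Me), C2–O, C4–O and C6 (phenethyl) are the carbons of a folded 3,5,7-trioxo-9-phenylnonanoate chain, and C3, the ring carbon between the two oxygen-bearing carbons, is the chain methylene best able to capture a prenyl electrophile.
2. The last disconnection is methanolysis of a 2,2-dimethyl-1,3-benzodioxin-4-one that ties the C1 carboxyl to the C2 oxygen. Before it, the C5 prenyl group is taken off by a retro-Claisen shift to a 1,1-dimethylallyl ether of the one free phenol.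
3. The key disconnection cuts the C3–CH2 (prenyl) bond and the C1–C6 ring bond together, back to an acyclic diketo-dioxinone prenyl ester (prenyl migration with loss of CO2, then aldol aromatisation).
4. The chain comes from two acylations: 3-phenylpropanoyl chloride on the beta-keto ester carbon, and prenyl malonyl chloride on the gamma carbon of the dienolate of 2,2,6-trimethyl-1,3-dioxin-4-one.
5. Ring order: the dioxinone ring is purchased, the benzene ring is closed onto it in step 5, and the dioxinone ring is opened in the last step.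

Key step: step 5

Remark: prenyl means 3-methylbut-2-en-1-yl throughout. Compounds 9, 10 and 11 are drawn as keto tautomers although they should exist largely as enols or chelates, and 9 is carried into step 5 without extensive purification.

**Route**

Step 1
Reactants: 1 Meldrum's acid (2,2-dimethyl-1,3-dioxane-4,6-dione); 2 prenol (3-methylbut-2-en-1-ol)
Product: 3 mono-prenyl malonate (3-[(3-methylbut-2-enyl)oxy]-3-oxopropanoic acid)
Conditions: toluene, 110 °C
Reagents that add atoms: none
Why: Alcoholysis of Meldrum's acid: on heating, prenol opens the bis-acylal with loss of acetone to leave the malonic half ester, and the free acid does not esterify further under these neutral conditions.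

Step 2
Reactants: 3 mono-prenyl malonate
Product: 4 prenyl malonyl chloride (3-methylbut-2-enyl 3-chloro-3-oxopropanoate)
Conditions: (COCl)2, DMF (cat.), CH2Cl2, 0 °C to rt; evaporate and use crude
Reagents that add atoms: oxalyl chloride, O=C(Cl)C(=O)Cl
Why: Acid chloride formation through the Vilsmeier-type chloroiminium species from DMF and oxalyl chloride is mild and gives only gaseous by-products, so the prenyl ester should survive if HCl is swept out and the crude chloride is used at once.

Step 3
Reactants: 5 2,2,6-trimethyl-4H-1,3-dioxin-4-one; 4 prenyl malonyl chloride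
Product: 7 prenyl 4-(2,2-dimethyl-4-oxo-4H-1,3-dioxin-6-yl)-3-oxobutanoate, via lithium dienolate 6 (not isolated)
Conditions: 5 (2.5 equiv), LiN(SiMe3)2 (2.5 equiv), THF, −78 °C; then 4 (1 equiv), −78 °C; 1 M HCl
Reagents that add atoms: none
Why: Crossed Claisen-type acylation: LiN(SiMe3)2 removes a proton from the C6 methyl group of 5 to give the extended dienolate 6, which is acylated by the acid chloride at its gamma (exocyclic) carbon, and the excess dienolate absorbs the more acidic proton of product 7 so that the acylation runs to completion.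

Step 4
Reactants: 7 prenyl 4-(2,2-dimethyl-4-oxo-4H-1,3-dioxin-6-yl)-3-oxobutanoate; 8 3-phenylpropanoyl chloride
Product: 9 diketo-dioxinone prenyl ester (3-methylbut-2-enyl 2-[(2,2-dimethyl-4-oxo-4H-1,3-dioxin-6-yl)acetyl]-3-oxo-5-phenylpentanoate)
Conditions: MgCl2, pyridine, CH2Cl2, 0 °C to rt; dilute HCl wash
Reagents that add atoms: none
Why: Magnesium-mediated C-acylation of a beta-keto ester: MgCl2 chelates the keto ester so that pyridine can deprotonate the CH2 between ketone and ester, and the chelated enolate is acylated at carbon by the acid chloride, leaving the dioxinone and its flanking CH2 untouched.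

Step 5
Reactants: 9 diketo-dioxinone prenyl ester
Product: 12 8-prenyl benzodioxinone phenol (7-hydroxy-2,2-dimethyl-8-(3-methylbut-2-enyl)-5-(2-phenylethyl)-4H-1,3-benzodioxin-4-one), via C-prenyl diketo-dioxinone 10 (not isolated), via cyclic aldol adduct 11 (not isolated)
Conditions: Pd(PPh3)4 (10 mol %), Cs2CO3, THF, 0 °C to rt; then cold 1 M HCl
Reagents that add atoms: none
Why: Zerovalent palladium ionises the prenyl ester of 9 to a pi-prenyl complex of divalent palladium and a beta-keto carboxylate; the enolised CH2 between the dioxinone C6 and the adjacent ketone attacks the unsubstituted CH2 terminus of the pi-prenyl ligand, and the beta-keto acid then loses CO2 to give 10. The closest known reaction type is the Tsuji–Trost decarboxylative allylation of allyl beta-keto esters, here with delivery to a remote carbon, as established for diketo-dioxinone allyl and prenyl esters on the way to 3-prenyl resorcylates. Cs2CO3 then forms the dioxinone dienolate, whose alpha carbon (C5 of the dioxinone, future C1) adds to the phenethyl ketone carbon (future C6) in a 6-exo-trig aldol closure to 11, and loss of water with enolisation of the remaining ketone gives the benzene ring fused to the dioxinone. No stereocentre has to be controlled, because the two sp3 centres of 11 are erased on aromatisation. The step needs prenylation at carbon and not oxygen, at the dioxinone-flanked carbon and not the carbon between the two ketones, and linear instead of branched attachment; the first two are secured because the soft stabilised enolate reacts at carbon while the competing carbon is still fully substituted by the carboxylate, and the third because the nucleophile approaches the less hindered terminus of the pi-prenyl ligand.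

Step 6
Reactants: 13 2-methylbut-3-en-2-ol
Product: 15 tert-butyl 2-methylbut-3-en-2-yl carbonate, via lithium alkoxide 14 (not isolated)
Conditions: n-BuLi, THF, 0 °C; then Boc2O, 0 °C to rt; H2O
Reagents that add atoms: di-tert-butyl dicarbonate (Boc2O), CC(C)(C)OC(=O)OC(=O)OC(C)(C)C
Why: Acylation of a tertiary lithium alkoxide with Boc2O gives the mixed carbonate directly, the alkoxide being needed because the hindered tertiary allylic alcohol is a poor nucleophile.

Step 7
Reactants: 12 8-prenyl benzodioxinone phenol; 15 tert-butyl 2-methylbut-3-en-2-yl carbonate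
Product: 16 reverse prenyl ether (2,2-dimethyl-7-[(2-methylbut-3-en-2-yl)oxy]-8-(3-methylbut-2-enyl)-5-(2-phenylethyl)-4H-1,3-benzodioxin-4-one)
Conditions: Pd(PPh3)4 (5 mol %), THF, 0 °C to rt
Reagents that add atoms: none
Why: Tsuji–Trost O-allylation: zerovalent palladium ionises the tertiary carbonate to a pi-(1,1-dimethylallyl) complex of divalent palladium with release of CO2 and tert-butoxide, which deprotonates the only free phenol, and the phenoxide attacks the more substituted terminus under kinetic control to give the tertiary ether, low temperature and short contact time preventing drift to the linear ether.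

Step 8
Reactants: 16 reverse prenyl ether
Product: 18 diprenyl benzodioxinone (7-hydroxy-2,2-dimethyl-6,8-bis(3-methylbut-2-enyl)-5-(2-phenylethyl)-4H-1,3-benzodioxin-4-one), via Claisen dienone 17 (not isolated)
Conditions: toluene (degassed, base-washed glassware), 110 °C
Reagents that add atoms: none
Why: Aromatic Claisen rearrangement: the concerted 3,3 shift through a six-membered transition state carries the allyl unit with inversion to C6, the only unsubstituted ortho carbon, so the 1,1-dimethylallyl ether becomes a linear prenyl group and dienone 17 tautomerises to the phenol, while a shift towards the substituted C8 can only revert.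

Step 9
Reactants: 18 diprenyl benzodioxinone
Product: 19 methyl 2,4-dihydroxy-3,5-bis(3-methylbut-2-enyl)-6-(2-phenylethyl)benzoate (target)
Conditions: NaOMe, MeOH (dry), 50 °C; then cold dilute HCl to pH 5
Reagents that add atoms: methanol, CO (delivered as sodium methoxide, C[O-].[Na+])
Why: Transesterification of the aryl ester acetal: methoxide adds to the C4 carbonyl, the ring opens, and the hemiketal oxide left on the C2 oxygen collapses to acetone and the phenoxide, giving the methyl ester, which is then shielded by two ortho substituents and a hydrogen bond from the C2 hydroxyl.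

**Compound list**

1 | Meldrum's acid (2,2-dimethyl-1,3-dioxane-4,6-dione) | CC1(C)OC(=O)CC(=O)O1 | starting material
2 | prenol (3-methylbut-2-en-1-ol) | CC(C)=CCO | starting material
3 | mono-prenyl malonate | CC(C)=CCOC(=O)CC(=O)O | intermediate
4 | prenyl malonyl chloride | CC(C)=CCOC(=O)CC(=O)Cl | intermediate
5 | 2,2,6-trimethyl-4H-1,3-dioxin-4-one | CC1=CC(=O)OC(C)(C)O1 | starting material
6 | lithium 2,2-dimethyl-6-methylidene-6H-1,3-dioxin-4-olate (dienolate of 5) | [Li+].C=C1C=C([O-])OC(C)(C)O1 | intermediate
7 | prenyl 4-(2,2-dimethyl-4-oxo-4H-1,3-dioxin-6-yl)-3-oxobutanoate | CC1(C)OC(=O)C=C(CC(=O)CC(=O)OCC=C(C)C)O1 | intermediate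
8 | 3-phenylpropanoyl chloride | O=C(Cl)CCc1ccccc1 | starting material
9 | 3-methylbut-2-enyl 2-[(2,2-dimethyl-4-oxo-4H-1,3-dioxin-6-yl)acetyl]-3-oxo-5-phenylpentanoate | CC1(C)OC(=O)C=C(CC(=O)C(C(=O)OCC=C(C)C)C(=O)CCc2ccccc2)O1 | intermediate
10 | 2,2-dimethyl-6-(2-methyl-6,8-dioxo-10-phenyldec-2-en-5-yl)-4H-1,3-dioxin-4-one | CC1(C)OC(=O)C=C(C(CC=C(C)C)C(=O)CC(=O)CCc2ccccc2)O1 | intermediate
11 | 5-hydroxy-2,2-dimethyl-8-(3-methylbut-2-enyl)-5-(2-phenylethyl)-5,6-dihydro-4H-1,3-benzodioxine-4,7(8H)-dione (mixture of diastereomers) | CC1(C)OC(=O)C2=C(O1)C(CC=C(C)C)C(=O)CC2(O)CCc1ccccc1 | intermediate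
12 | 7-hydroxy-2,2-dimethyl-8-(3-methylbut-2-enyl)-5-(2-phenylethyl)-4H-1,3-benzodioxin-4-one | CC1(C)OC(=O)c2c(CCc3ccccc3)cc(O)c(CC=C(C)C)c2O1 | intermediate
13 | 2-methylbut-3-en-2-ol | C=CC(C)(C)O | starting material
14 | lithium 2-methylbut-3-en-2-olate | [Li+].C=CC(C)(C)[O-] | intermediate
15 | tert-butyl 2-methylbut-3-en-2-yl carbonate | C=CC(C)(C)OC(=O)OC(C)(C)C | intermediate
16 | 2,2-dimethyl-7-[(2-methylbut-3-en-2-yl)oxy]-8-(3-methylbut-2-enyl)-5-(2-phenylethyl)-4H-1,3-benzodioxin-4-one | CC1(C)OC(=O)c2c(CCc3ccccc3)cc(OC(C)(C)C=C)c(CC=C(C)C)c2O1 | intermediate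
17 | 2,2-dimethyl-6,8-bis(3-methylbut-2-enyl)-5-(2-phenylethyl)-4H-1,3-benzodioxine-4,7(6H)-dione | CC1(C)OC(=O)C2=C(CCc3ccccc3)C(CC=C(C)C)C(=O)C(CC=C(C)C)=C2O1 | intermediate
18 | 7-hydroxy-2,2-dimethyl-6,8-bis(3-methylbut-2-enyl)-5-(2-phenylethyl)-4H-1,3-benzodioxin-4-one | CC1(C)OC(=O)c2c(CCc3ccccc3)c(CC=C(C)C)c(O)c(CC=C(C)C)c2O1 | intermediate
19 | methyl 2,4-dihydroxy-3,5-bis(3-methylbut-2-enyl)-6-(2-phenylethyl)benzoate | COC(=O)c1c(O)c(CC=C(C)C)c(O)c(CC=C(C)C)c1CCc1ccccc1 | target

**Step count**

Total steps: 9. Longest linear sequence: 8 (steps 1 to 5, then 7 to 9; step 6 is a one-step side branch).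

**Steps most likely to fail, with fallbacks**

Step 5. The prenyl unit may be delivered to oxygen or to the wrong chain carbon, or the enolate may be protonated after CO2 loss so that the prenyl group leaves the molecule, giving an unprenylated or wrongly prenylated arene. The fallback sets out from 9 and separates ring formation from prenylation. Pd(PPh3)4 with morpholine as prenyl acceptor in THF at 0 °C should remove the ester with decarboxylation and give the unprenylated diketo-dioxinone 2,2-dimethyl-6-(2,4-dioxo-6-phenylhexyl)-4H-1,3-dioxin-4-one F1. Cs2CO3 or Et3N in THF should aromatise this to 7-hydroxy-2,2-dimethyl-5-(2-phenylethyl)-4H-1,3-benzodioxin-4-one F2. O-Allylation with carbonate 15 under Pd(PPh3)4 should give the reverse prenyl ether 2,2-dimethyl-7-[(2-methylbut-3-en-2-yl)oxy]-5-(2-phenylethyl)-4H-1,3-benzodioxin-4-one F3. Its Claisen rearrangement in toluene at 110 °C is expected to favour C8, the carbon between the two oxygen-bearing carbons and remote from the phenethyl group, which returns the route at 12. Any C6 isomer, 7-hydroxy-2,2-dimethyl-6-(3-methylbut-2-enyl)-5-(2-phenylethyl)-4H-1,3-benzodioxin-4-one F4, is not lost, because the target carries prenyl groups on both ortho carbons. The same etherification gives 2,2-dimethyl-7-[(2-methylbut-3-en-2-yl)oxy]-6-(3-methylbut-2-enyl)-5-(2-phenylethyl)-4H-1,3-benzodioxin-4-one F5, and Claisen rearrangement of F5 to C8 rejoins the route at 18.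

Step 7. The hindered, electron-poor phenoxide may attack the tertiary terminus too slowly, so that the palladium catalyst equilibrates the product to the linear prenyl ether or C-allylation competes. The fallback sets out from 12 and builds the tertiary ether by copper-catalysed propargylation. 3-Chloro-3-methylbut-1-yne with CuCl2 (cat.) and DBU in MeCN at 0 °C should give the 1,1-dimethylpropargyl ether 2,2-dimethyl-7-[(2-methylbut-3-yn-2-yl)oxy]-8-(3-methylbut-2-enyl)-5-(2-phenylethyl)-4H-1,3-benzodioxin-4-one F6. Partial hydrogenation of the alkyne (H2, Pd/CaCO3 poisoned with Pb(OAc)2, quinoline, EtOAc), which should leave the trisubstituted prenyl alkene alone, returns the route at 16.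

Step 8. The tertiary allyl–oxygen bond may break heterolytically on heating, returning phenol 12 and isoprene, or traces of acid may close the new ortho-prenyl phenol onto its alkene as a chroman. The fallback sets out from 12 and uses a primary allyl ether, which cannot ionise in this way. Allyl bromide with K2CO3 in acetone should give the allyl ether 2,2-dimethyl-8-(3-methylbut-2-enyl)-5-(2-phenylethyl)-7-(prop-2-enyloxy)-4H-1,3-benzodioxin-4-one F7. Claisen rearrangement in N,N-diethylaniline at 190 °C should give the C6 allyl phenol 7-hydroxy-2,2-dimethyl-8-(3-methylbut-2-enyl)-5-(2-phenylethyl)-6-(prop-2-enyl)-4H-1,3-benzodioxin-4-one F8. Cross-metathesis with excess 2-methylbut-2-ene and second-generation Grubbs catalyst in CH2Cl2 should convert the allyl group into prenyl, the existing prenyl group exchanging only degenerately, and return the route at 18.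

**Further compounds**

F1 | step 5 | 2,2-dimethyl-6-(2,4-dioxo-6-phenylhexyl)-4H-1,3-dioxin-4-one | CC1(C)OC(=O)C=C(CC(=O)CC(=O)CCc2ccccc2)O1
F2 | step 5 | 7-hydroxy-2,2-dimethyl-5-(2-phenylethyl)-4H-1,3-benzodioxin-4-one | CC1(C)OC(=O)c2c(CCc3ccccc3)cc(O)cc2O1
F3 | step 5 | 2,2-dimethyl-7-[(2-methylbut-3-en-2-yl)oxy]-5-(2-phenylethyl)-4H-1,3-benzodioxin-4-one | CC1(C)OC(=O)c2c(CCc3ccccc3)cc(OC(C)(C)C=C)cc2O1
F4 | step 5 | 7-hydroxy-2,2-dimethyl-6-(3-methylbut-2-enyl)-5-(2-phenylethyl)-4H-1,3-benzodioxin-4-one | CC1(C)OC(=O)c2c(CCc3ccccc3)c(CC=C(C)C)c(O)cc2O1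
F5 | step 5 | 2,2-dimethyl-7-[(2-methylbut-3-en-2-yl)oxy]-6-(3-methylbut-2-enyl)-5-(2-phenylethyl)-4H-1,3-benzodioxin-4-one | CC1(C)OC(=O)c2c(CCc3ccccc3)c(CC=C(C)C)c(OC(C)(C)C=C)cc2O1
F6 | step 7 | 2,2-dimethyl-7-[(2-methylbut-3-yn-2-yl)oxy]-8-(3-methylbut-2-enyl)-5-(2-phenylethyl)-4H-1,3-benzodioxin-4-one | CC1(C)OC(=O)c2c(CCc3ccccc3)cc(OC(C)(C)C#C)c(CC=C(C)C)c2O1
F7 | step 8 | 2,2-dimethyl-8-(3-methylbut-2-enyl)-5-(2-phenylethyl)-7-(prop-2-enyloxy)-4H-1,3-benzodioxin-4-one | CC1(C)OC(=O)c2c(CCc3ccccc3)cc(OCC=C)c(CC=C(C)C)c2O1
F8 | step 8 | 7-hydroxy-2,2-dimethyl-8-(3-methylbut-2-enyl)-5-(2-phenylethyl)-6-(prop-2-enyl)-4H-1,3-benzodioxin-4-one | CC1(C)OC(=O)c2c(CCc3ccccc3)c(CC=C)c(O)c(CC=C(C)C)c2O1
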